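**Plan**

- Retrosynthesis: the quinone ring (ring A) is traced back to a 2,3,5-trimethoxyphenyl ring and the acetate to a secondary C–B bond. Two bonds are then cut at once: aryl–C1' and C2'–C3' (C1' = benzylic CH2, C2' = acetoxy carbon, C3' = first carbon of the tridecyl chain).
- Enabling feature: in the triad aryl C1–C1'–C2'(O)–C3' the only stereocentre lies between a benzylic methylene and a primary alkyl chain. This maps onto aryl triflate (electrophile), vinyl group (C1'–C2') and migrating group of a vinylboron ate complex, with boron standing in for the C2' oxygen. Ring A is a six-membered carbocycle whose para-related oxygens at C2 and C5 can be carried as methyl ethers.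
- Forward: tridecyl-B(pin) (from 1-tridecene) and vinyllithium (from tetravinyltin) give the ate complex. 2,3,5-Trimethoxyphenyl triflate is made in three steps from 2-hydroxy-4,6-dimethoxybenzaldehyde. One palladium-catalysed step joins the three pieces; no ring is formed in the route.
- Finish: C–B oxidation, acetylation, then oxidative demethylation to the methoxy-para-quinone.
- Stereochemistry: C2' (R) is set by the chiral MandyPhos ligand in the coupling and carried through C–B to C–O oxidation with retention; no later step touches a bond at C2'.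

Key step: step 6

Assumption: the (Rp,Rp) antipode of the ligand is taken to deliver the R boronate; the sense is to be checked on alcohol 12 (MTPA esters), and the (Sp,Sp) antipode is used without other change if the opposite sense is found.

**Step 1**
Reactants: 1 1-tridecene
Product: 2 4,4,5,5-tetramethyl-2-tridecyl-1,3,2-dioxaborolane
Conditions: HBpin, [Ir(cod)Cl]2 (cat.), dppm (cat.), CH2Cl2, rt
Reagents that add atoms: pinacolborane, [H]B1OC(C)(C)C(C)(C)O1
Why: Iridium-catalysed anti-Markovnikov hydroboration of a terminal alkene with pinacolborane should place boron on the terminal carbon and gives a boronic ester that has never seen halide.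

**Step 2**
Reactants: 3 tetravinyltin
Product: 4 vinyllithium
Conditions: n-BuLi (4 equiv), pentane, 0 °C to rt; filter under Ar, wash (pentane), dissolve in THF, titrate
Reagents that add atoms: n-butyllithium, [Li]CCCC
Why: Tin–lithium exchange (transmetallation) should precipitate halide-free vinyllithium from pentane while tetrabutyltin stays in solution.

**Step 3**
Reactants: 5 2-hydroxy-4,6-dimethoxybenzaldehyde
Product: 6 2-formyl-3,5-dimethoxyphenyl trifluoromethanesulfonate
Conditions: Tf2O, pyridine, CH2Cl2, 0 °C to rt
Reagents that add atoms: trifluoromethanesulfonic anhydride, O=S(=O)(OS(=O)(=O)C(F)(F)F)C(F)(F)F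
Why: O-Sulfonylation of the phenol with triflic anhydride and pyridine installs a group that protects this oxygen during the next oxidation and later serves as the coupling handle.

**Step 4**
Reactants: 6 2-formyl-3,5-dimethoxyphenyl trifluoromethanesulfonate
Product: 8 2-hydroxy-3,5-dimethoxyphenyl trifluoromethanesulfonate, via aryl formate 7 (not isolated)
Conditions: mCPBA, CH2Cl2, 0 °C to rt; then MeOH, HCl (cat.), rt
Reagents that add atoms: 3-chloroperoxybenzoic acid (mCPBA), OOC(=O)c1cccc(Cl)c1
Why: In this Baeyer–Villiger (Dakin-type) oxidation the ring, activated by ortho- and para-methoxy groups, should migrate in preference to hydride in the Criegee intermediate, and acid-catalysed methanolysis of the formate frees the phenol without forming a phenoxide next to the triflate.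

**Step 5**
Reactants: 8 2-hydroxy-3,5-dimethoxyphenyl trifluoromethanesulfonate
Product: 9 2,3,5-trimethoxyphenyl trifluoromethanesulfonate
Conditions: MeI, K2CO3, acetone, 40 °C
Reagents that add atoms: iodomethane, CI
Why: Williamson O-methylation under weakly basic conditions is tolerated by aryl triflates, and O-to-O triflyl transfer is not expected because an in-line displacement at sulfur cannot be reached through a five-membered cyclic arrangement.

**Step 6**
Reactants: 2 4,4,5,5-tetramethyl-2-tridecyl-1,3,2-dioxaborolane; 4 vinyllithium; 9 2,3,5-trimethoxyphenyl trifluoromethanesulfonate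
Product: 11 (R)-4,4,5,5-tetramethyl-2-[1-(2,3,5-trimethoxyphenyl)pentadecan-2-yl]-1,3,2-dioxaborolane, via lithium vinylboron ate complex 10 (not isolated)
Conditions: 2 (1.2 equiv), 4 (1.2 equiv), THF, 0 °C to rt; then 9 (1.0 equiv), Pd(OAc)2 (2 mol %), (Rp,Rp)-MandyPhos (ferrocene bisphosphine with di(3,5-xylyl)phosphino groups, 2.4 mol %), THF, 60 °C
Reagents that add atoms: none
Why: Vinyllithium 4 adds to the vacant orbital on boron of 2 to give the four-coordinate ate complex 10, while oxidative addition of triflate 9 to zerovalent palladium gives a cationic arylpalladium species (divalent palladium) whose weakly bound triflate leaves a site for the vinyl group of 10. π-Activation by the metal triggers a 1,2-metallate shift in which the tridecyl group moves from boron to C2' anti to palladium (forming C2'–C3'), and reductive elimination from the resulting alkyl(aryl)palladium joins the aryl carbon to C1' and returns zerovalent palladium. The closest known reaction type is the palladium-catalysed enantioselective conjunctive cross-coupling of vinylboron ate complexes with aryl triflates, for which primary alkyl migrating groups and electron-rich aryl triflates are established partners. No ring is closed; the single new stereocentre C2' is set in the migration step by the C2-symmetric MandyPhos ligand, which selects the alkene face bound by palladium, and boron marks the site of the future oxygen. The step needs conjunctive coupling to outrun direct Suzuki–Miyaura transfer of vinyl or tridecyl and β-hydride elimination: the halide-free ate complex and the triflate keep palladium cationic and alkene-philic, the pinacol ligand slows transmetallation, and the wide-bite-angle bisphosphine should speed reductive elimination.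

**Step 7**
Reactants: 11 (R)-4,4,5,5-tetramethyl-2-[1-(2,3,5-trimethoxyphenyl)pentadecan-2-yl]-1,3,2-dioxaborolane
Product: 12 (R)-1-(2,3,5-trimethoxyphenyl)pentadecan-2-ol
Conditions: NaOH (3 M aq), H2O2 (30 % aq), THF, 0 °C to rt
Reagents that add atoms: hydrogen peroxide, OO
Why: Hydroperoxide oxidation of the C–B bond proceeds by 1,2-shift of the alkyl group from boron to oxygen with retention, so the R configuration at C2' should pass unchanged into the alcohol (enantiomeric purity to be determined at this stage on a chiral phase).

**Step 8**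
Reactants: 12 (R)-1-(2,3,5-trimethoxyphenyl)pentadecan-2-ol
Product: 13 (R)-1-(2,3,5-trimethoxyphenyl)pentadecan-2-yl acetate
Conditions: Ac2O, pyridine, DMAP (cat.), CH2Cl2, rt
Reagents that add atoms: acetic anhydride, CC(=O)OC(C)=O
Why: DMAP-catalysed O-acylation of the secondary alcohol breaks no bond at C2' and masks the hydroxyl before the ring oxidation.

**Step 9**
Reactants: 13 (R)-1-(2,3,5-trimethoxyphenyl)pentadecan-2-yl acetate
Product: 14 (R)-1-(5-methoxy-3,6-dioxocyclohexa-1,4-dien-1-yl)pentadecan-2-yl acetate
Conditions: (NH4)2Ce(NO3)6 (2.5 equiv), aqueous MeCN, 0 °C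
Reagents that add atoms: water, O
Why: Oxidative demethylation by tetravalent cerium (single-electron oxidation of the arene, attack of water, loss of methanol) should convert the para-related 2- and 5-methoxy groups into the para-quinone and keep the 3-methoxy group as a vinylogous ester, with the acetate and C2' untouched.

**Compound list**

1 | 1-tridecene | CCCCCCCCCCCC=C | starting material
2 | 4,4,5,5-tetramethyl-2-tridecyl-1,3,2-dioxaborolane | CCCCCCCCCCCCCB1OC(C)(C)C(C)(C)O1 | intermediate
3 | tetravinyltin | C=C[Sn](C=C)(C=C)C=C | starting material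
4 | vinyllithium | [Li]C=C | intermediate
5 | 2-hydroxy-4,6-dimethoxybenzaldehyde | O=Cc1c(O)cc(OC)cc1OC | starting material
6 | 2-formyl-3,5-dimethoxyphenyl trifluoromethanesulfonate | O=Cc1c(OS(=O)(=O)C(F)(F)F)cc(OC)cc1OC | intermediate
7 | 2,4-dimethoxy-6-(trifluoromethanesulfonyloxy)phenyl formate | O=COc1c(OS(=O)(=O)C(F)(F)F)cc(OC)cc1OC | intermediate
8 | 2-hydroxy-3,5-dimethoxyphenyl trifluoromethanesulfonate | Oc1c(OS(=O)(=O)C(F)(F)F)cc(OC)cc1OC | intermediate
9 | 2,3,5-trimethoxyphenyl trifluoromethanesulfonate | COc1cc(OC)c(OC)c(OS(=O)(=O)C(F)(F)F)c1 | intermediate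
10 | lithium 4,4,5,5-tetramethyl-2-tridecyl-2-vinyl-1,3,2-dioxaborolan-2-uide (ate complex) | [Li+].CCCCCCCCCCCCC[B-]1(C=C)OC(C)(C)C(C)(C)O1 | intermediate
11 | (R)-4,4,5,5-tetramethyl-2-[1-(2,3,5-trimethoxyphenyl)pentadecan-2-yl]-1,3,2-dioxaborolane | CCCCCCCCCCCCC[C@H](Cc1cc(OC)cc(OC)c1OC)B1OC(C)(C)C(C)(C)O1 | intermediate
12 | (R)-1-(2,3,5-trimethoxyphenyl)pentadecan-2-ol | CCCCCCCCCCCCC[C@H](Cc1cc(OC)cc(OC)c1OC)O | intermediate
13 | (R)-1-(2,3,5-trimethoxyphenyl)pentadecan-2-yl acetate | CCCCCCCCCCCCC[C@H](Cc1cc(OC)cc(OC)c1OC)OC(C)=O | intermediate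
14 | (R)-1-(5-methoxy-3,6-dioxocyclohexa-1,4-dien-1-yl)pentadecan-2-yl acetate | CCCCCCCCCCCCC[C@H](CC1=CC(=O)C=C(OC)C1=O)OC(C)=O | target

**Step count**

Total step count: 9.
Longest linear sequence: 7 steps (steps 3 to 9, from 5).

**Steps most likely to fail**

Step 6. Oxidative addition of the electron-rich, ortho-methoxylated triflate may be slow, so that direct vinyl transfer or β-hydride elimination competes, or the ligand may discriminate the alkene faces poorly. The fallback sets out from 9 and comes back at 12. Stille allylation of 9 with allyltributylstannane (Pd(PPh3)4, LiCl, DMF) would give 1-allyl-2,3,5-trimethoxybenzene F1. Epoxidation with mCPBA (NaHCO3, CH2Cl2) would give racemic 2-(2,3,5-trimethoxybenzyl)oxirane F2. Hydrolytic kinetic resolution with water and the (salen)Co(OAc) catalyst antipode that consumes the R epoxide would leave (S)-2-(2,3,5-trimethoxybenzyl)oxirane F3. CuI-catalysed opening at the terminal carbon with dodecylmagnesium bromide would then give alcohol 12 with C2' already R, and the route resumes at step 8.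

Step 4. The electron-withdrawing triflate may lower the migratory aptitude of the ring so that hydride migration (giving the benzoic acid) competes, or the sulfonate may be lost during formate cleavage. The fallback sets out from 5 and comes back at 9. Benzylation of 5 (BnBr, K2CO3, DMF) would give 2-(benzyloxy)-4,6-dimethoxybenzaldehyde F4. Baeyer–Villiger oxidation with mCPBA would give 2-(benzyloxy)-4,6-dimethoxyphenyl formate F5, which is not isolated, and methanolysis would give 2-(benzyloxy)-4,6-dimethoxyphenol F6. Methylation (MeI, K2CO3) would give 1-(benzyloxy)-2,3,5-trimethoxybenzene F7. Hydrogenolysis (H2, Pd/C, EtOAc) would give 2,3,5-trimethoxyphenol F8, and triflation (Tf2O, pyridine) would give 9.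

Step 9. The oxidation may be unselective: attack at the adjacent 2,3-dimethoxy pair, oxidative dimerisation, or over-oxidation of the electron-rich ring on the last, most valuable intermediate. The fallback sets out from 8 and comes back at 14; it differentiates the C2 oxygen of ring A so that the final oxidation is that of a para-methoxyphenol. Benzylation of 8 (BnBr, K2CO3, acetone) would give 2-(benzyloxy)-3,5-dimethoxyphenyl trifluoromethanesulfonate F9. Coupling with ate complex 10 under the conditions of step 6 would give (R)-2-{1-[2-(benzyloxy)-3,5-dimethoxyphenyl]pentadecan-2-yl}-4,4,5,5-tetramethyl-1,3,2-dioxaborolane F10. Oxidation (NaOH, H2O2) would give (R)-1-[2-(benzyloxy)-3,5-dimethoxyphenyl]pentadecan-2-ol F11, and acetylation would give (R)-1-[2-(benzyloxy)-3,5-dimethoxyphenyl]pentadecan-2-yl acetate F12. Hydrogenolysis (H2, Pd/C) would give (R)-1-(2-hydroxy-3,5-dimethoxyphenyl)pentadecan-2-yl acetate F13. Mild two-electron oxidation with PhI(OAc)2 in aqueous MeCN at 0 °C would then give 14 with loss of the para methoxy group only.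

**Further compounds**

F1 | step 6 | 1-allyl-2,3,5-trimethoxybenzene | C=CCc1cc(OC)cc(OC)c1OC
F2 | step 6 | racemic 2-(2,3,5-trimethoxybenzyl)oxirane | C1C(Cc2cc(OC)cc(OC)c2OC)O1
F3 | step 6 | (S)-2-(2,3,5-trimethoxybenzyl)oxirane | C1[C@H](Cc2cc(OC)cc(OC)c2OC)O1
F4 | step 4 | 2-(benzyloxy)-4,6-dimethoxybenzaldehyde | O=Cc1c(OCc2ccccc2)cc(OC)cc1OC
F5 | step 4 | 2-(benzyloxy)-4,6-dimethoxyphenyl formate | O=COc1c(OCc2ccccc2)cc(OC)cc1OC
F6 | step 4 | 2-(benzyloxy)-4,6-dimethoxyphenol | Oc1c(OCc2ccccc2)cc(OC)cc1OC
F7 | step 4 | 1-(benzyloxy)-2,3,5-trimethoxybenzene | COc1c(OCc2ccccc2)cc(OC)cc1OC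
F8 | step 4 | 2,3,5-trimethoxyphenol | COc1c(O)cc(OC)cc1OC
F9 | step 9 | 2-(benzyloxy)-3,5-dimethoxyphenyl trifluoromethanesulfonate | COc1cc(OC)c(OCc2ccccc2)c(OS(=O)(=O)C(F)(F)F)c1
F10 | step 9 | (R)-2-{1-[2-(benzyloxy)-3,5-dimethoxyphenyl]pentadecan-2-yl}-4,4,5,5-tetramethyl-1,3,2-dioxaborolane | CCCCCCCCCCCCC[C@H](Cc1cc(OC)cc(OC)c1OCc2ccccc2)B1OC(C)(C)C(C)(C)O1
F11 | step 9 | (R)-1-[2-(benzyloxy)-3,5-dimethoxyphenyl]pentadecan-2-ol | CCCCCCCCCCCCC[C@H](Cc1cc(OC)cc(OC)c1OCc2ccccc2)O
F12 | step 9 | (R)-1-[2-(benzyloxy)-3,5-dimethoxyphenyl]pentadecan-2-yl acetate | CCCCCCCCCCCCC[C@H](Cc1cc(OC)cc(OC)c1OCc2ccccc2)OC(C)=O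
F13 | step 9 | (R)-1-(2-hydroxy-3,5-dimethoxyphenyl)pentadecan-2-yl acetate | CCCCCCCCCCCCC[C@H](Cc1cc(OC)cc(OC)c1O)OC(C)=O
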